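## Retrosynthetic overview

1. The target comes from global desilylation of its bis-silyl ether, made by Yamaguchi acylation of the macrocyclic C8 alcohol with silyl-protected (E)-4-hydroxy-2-methylbut-2-enoic acid.
2. The ten-membered ring (second ring) is closed by ring-closing metathesis, forming the cis C1=C10 bond between a butenyl-terminated C6 side chain and a methallyl carbinol C7 side chain on a trans γ-lactone.
3. The C11 methyl comes from trans-selective lactone enolate methylation; the C8 carbinol from reagent-controlled methallylboration of a lactone carbaldehyde.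
4. Key union (C6–C7): Evans boron syn-aldol between a succinate-derived (S)-benzyloxazolidinone imide (fragment B) and a (Z)-β,β-disubstituted enal (fragment A); the adduct closes to the trans γ-lactone (first ring).
5. The enal comes from propargyl alcohol by syn-carbocupration of a 4-silyloxybut-2-ynoate, which fixes the C4=C5 geometry.

Assumption: the target is taken as drawn, 6R,7R,8S,11S with a cis ring C1=C10 and a trans ring C4=C5 (both Z by CIP); germacrane locants are used (ring C1–C10, lactone C11–C13 on C7/C6, C14 = methyl on C10, C15 = CH2OH on C4); Grignard and borane reagent solutions are bought.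

## Route

Step 1
Reactants: 1 prop-2-yn-1-ol
Product: 2 tert-butyl(diphenyl)(prop-2-yn-1-yloxy)silane
Conditions: TBDPSCl, imidazole, CH2Cl2, 0 °C to rt
Reagents that add atoms: tert-butyl(chloro)diphenylsilane, CC(C)(C)[Si](Cl)(c1ccccc1)c1ccccc1
Why: Imidazole-promoted silylation of a primary alcohol gives a silyl ether robust enough to last until the final step.

Step 2
Reactants: 2 tert-butyl(diphenyl)(prop-2-yn-1-yloxy)silane
Product: 4 methyl 4-[(tert-butyldiphenylsilyl)oxy]but-2-ynoate, via lithium acetylide 3 (not isolated)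
Conditions: n-BuLi, THF, −78 °C; ClCO2Me, −78 to 0 °C
Reagents that add atoms: methyl chloroformate, COC(=O)Cl
Why: Deprotonation of the terminal alkyne and C-acylation of the acetylide with a chloroformate gives the ynoate, whose ester carbon becomes C6.

Step 3
Reactants: 4 methyl 4-[(tert-butyldiphenylsilyl)oxy]but-2-ynoate
Product: 6 methyl (2Z)-3-{[(tert-butyldiphenylsilyl)oxy]methyl}hepta-2,6-dienoate, via alkenylcopper 5 (not isolated)
Conditions: but-3-enylmagnesium bromide, CuBr·SMe2 (1:1), THF, −78 °C; then 4; NH4Cl/MeOH at −78 °C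
Reagents that add atoms: but-3-enylmagnesium bromide, C=CCC[Mg]Br
Why: syn-Carbocupration of the ynoate followed by protonation with retention at −78 °C puts the butenyl group trans and the CH2OSi group cis to the ester, which fixes the C4=C5 geometry of the target.

Step 4
Reactants: 6 methyl (2Z)-3-{[(tert-butyldiphenylsilyl)oxy]methyl}hepta-2,6-dienoate
Product: 7 (2Z)-3-{[(tert-butyldiphenylsilyl)oxy]methyl}hepta-2,6-dien-1-ol
Conditions: iBu2AlH (2.2 equiv), CH2Cl2, −78 °C; aq. potassium sodium tartrate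
Reagents that add atoms: none
Why: 1,2-Reduction of the enoate with the aluminium hydride gives the allylic alcohol without touching the alkene geometry.

Step 5
Reactants: 7 (2Z)-3-{[(tert-butyldiphenylsilyl)oxy]methyl}hepta-2,6-dien-1-ol
Product: 8 (2Z)-3-{[(tert-butyldiphenylsilyl)oxy]methyl}hepta-2,6-dienal
Conditions: activated MnO2, CH2Cl2, rt
Reagents that add atoms: none
Why: Neutral allylic oxidation with MnO2 gives the enal (fragment A) without Z/E isomerisation.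

Step 6
Reactants: 9 (4S)-4-benzyl-1,3-oxazolidin-2-one; 10 methyl 4-chloro-4-oxobutanoate
Product: 12 methyl 4-[(4S)-4-benzyl-2-oxo-1,3-oxazolidin-3-yl]-4-oxobutanoate, via N-lithio oxazolidinone 11 (not isolated)
Conditions: n-BuLi, THF, −78 °C; then 10, −78 to 0 °C
Reagents that add atoms: none
Why: N-Acylation of the lithiated Evans auxiliary with the succinic half-ester chloride gives the imide (fragment B) carrying C8, C7, C11 and C12.

Step 7
Reactants: 12 methyl 4-[(4S)-4-benzyl-2-oxo-1,3-oxazolidin-3-yl]-4-oxobutanoate; 8 (2Z)-3-{[(tert-butyldiphenylsilyl)oxy]methyl}hepta-2,6-dienal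
Product: 15 (4S)-4-benzyl-3-{[(2R,3S)-2-[(1Z)-2-{[(tert-butyldiphenylsilyl)oxy]methyl}hexa-1,5-dien-1-yl]-5-oxooxolan-3-yl]carbonyl}-1,3-oxazolidin-2-one, via boron enolate 13 (not isolated), via syn-aldol adduct 14 (not isolated)
Conditions: Bu2BOTf, iPr2NEt, CH2Cl2, 0 °C; 8, −78 to 0 °C; pH 7 buffer, MeOH, H2O2, 0 °C; PPTS (cat.), CH2Cl2, rt
Reagents that add atoms: none
Why: Evans syn-aldol of the (Z)-boron enolate through a Zimmerman–Traxler chair, with the benzyl group shielding one face, sets C6 (R) and C7 together, and the γ-hydroxy methyl ester then lactonises to the trans-4,5-disubstituted γ-lactone.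

Step 8
Reactants: 15 (4S)-4-benzyl-3-{[(2R,3S)-2-[(1Z)-2-{[(tert-butyldiphenylsilyl)oxy]methyl}hexa-1,5-dien-1-yl]-5-oxooxolan-3-yl]carbonyl}-1,3-oxazolidin-2-one
Product: 16 (4R,5R)-5-[(1Z)-2-{[(tert-butyldiphenylsilyl)oxy]methyl}hexa-1,5-dien-1-yl]-4-(hydroxymethyl)oxolan-2-one
Conditions: NaBH4, THF/H2O (4:1), 0 °C; aq. NH4Cl
Reagents that add atoms: none
Why: Borohydride reduces the activated exocyclic imide carbonyl much faster than the γ-lactone (reductive auxiliary removal), turning C8 into a primary alcohol and returning the oxazolidinone.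

Step 9
Reactants: 16 (4R,5R)-5-[(1Z)-2-{[(tert-butyldiphenylsilyl)oxy]methyl}hexa-1,5-dien-1-yl]-4-(hydroxymethyl)oxolan-2-one
Product: 17 (2R,3S)-2-[(1Z)-2-{[(tert-butyldiphenylsilyl)oxy]methyl}hexa-1,5-dien-1-yl]-5-oxooxolane-3-carbaldehyde
Conditions: Dess–Martin periodinane, NaHCO3, CH2Cl2, 0 °C to rt; used crude
Reagents that add atoms: none
Why: Buffered Dess–Martin oxidation gives the β-acyloxy aldehyde without base, so C7 neither epimerises nor eliminates.

Step 10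
Reactants: 17 (2R,3S)-2-[(1Z)-2-{[(tert-butyldiphenylsilyl)oxy]methyl}hexa-1,5-dien-1-yl]-5-oxooxolane-3-carbaldehyde
Product: 19 (4R,5R)-5-[(1Z)-2-{[(tert-butyldiphenylsilyl)oxy]methyl}hexa-1,5-dien-1-yl]-4-[(1S)-1-hydroxy-3-methylbut-3-en-1-yl]oxolan-2-one, via borinate ester 18 (not isolated)
Conditions: (−)-Ipc2BOMe, 2-methylallylmagnesium chloride, Et2O, −78 °C to rt; then 17, −78 °C; pH 7 buffer, H2O2, MeOH, 0 °C
Reagents that add atoms: (−)-B-(2-methylallyl)diisopinocampheylborane, CC(=C)CB([C@@H]1C[C@@H]2C[C@H]([C@H]1C)C2(C)C)[C@@H]1C[C@@H]2C[C@H]([C@H]1C)C2(C)C, made in the flask from 2-methylallylmagnesium chloride, CC(=C)C[Mg]Cl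
Why: Brown asymmetric methallylboration through a closed chair transition state is reagent-controlled, the (+)-α-pinene-derived borane adding to the Si face of the aldehyde to set C8 as S and to install C9, C10 and C14.

Step 11
Reactants: 19 (4R,5R)-5-[(1Z)-2-{[(tert-butyldiphenylsilyl)oxy]methyl}hexa-1,5-dien-1-yl]-4-[(1S)-1-hydroxy-3-methylbut-3-en-1-yl]oxolan-2-one
Product: 20 (4S,5R)-5-[(1Z)-2-{[(tert-butyldiphenylsilyl)oxy]methyl}hexa-1,5-dien-1-yl]-4-[(1S)-3-methyl-1-[(triethylsilyl)oxy]but-3-en-1-yl]oxolan-2-one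
Conditions: TESOTf, 2,6-lutidine, CH2Cl2, −78 °C
Reagents that add atoms: triethylsilyl trifluoromethanesulfonate, CC[Si](CC)(CC)OS(=O)(=O)C(F)(F)F
Why: Silylation of the secondary alcohol under non-nucleophilic conditions blocks lactone migration to O8 and protects the hydroxyl for the enolate step.

Step 12
Reactants: 20 (4S,5R)-5-[(1Z)-2-{[(tert-butyldiphenylsilyl)oxy]methyl}hexa-1,5-dien-1-yl]-4-[(1S)-3-methyl-1-[(triethylsilyl)oxy]but-3-en-1-yl]oxolan-2-one
Product: 22 (3S,4S,5R)-5-[(1Z)-2-{[(tert-butyldiphenylsilyl)oxy]methyl}hexa-1,5-dien-1-yl]-3-methyl-4-[(1S)-3-methyl-1-[(triethylsilyl)oxy]but-3-en-1-yl]oxolan-2-one, via lithium enolate 21 (not isolated)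
Conditions: LiN(iPr)2, THF, −78 °C; MeI, −78 to −40 °C
Reagents that add atoms: iodomethane, CI
Why: Lactone enolate alkylation occurs anti to the bulky C7 substituent, giving the 3,4-trans methyl lactone (11S), which is also the thermodynamically preferred all-trans arrangement.

Step 13
Reactants: 22 (3S,4S,5R)-5-[(1Z)-2-{[(tert-butyldiphenylsilyl)oxy]methyl}hexa-1,5-dien-1-yl]-3-methyl-4-[(1S)-3-methyl-1-[(triethylsilyl)oxy]but-3-en-1-yl]oxolan-2-one
Product: 23 (3S,3aS,4S,6Z,10Z,11aR)-10-{[(tert-butyldiphenylsilyl)oxy]methyl}-3,6-dimethyl-4-[(triethylsilyl)oxy]-3a,4,5,8,9,11a-hexahydrocyclodeca[b]furan-2(3H)-one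
Conditions: second-generation Grubbs catalyst, RuCl2(=CHPh)(H2IMes)(PCy3) (10–20 mol %), 1,4-benzoquinone (20 mol %), toluene (1 mM), 60 °C, Ar sparge
Reagents that add atoms: none
Why: Ring-closing metathesis initiates at the monosubstituted C1 vinyl group and closes onto the 1,1-disubstituted methallyl alkene with loss of ethene, and a ten-membered ring that already holds a trans alkene and a trans-fused lactone accommodates the new trisubstituted C1=C10 bond only as the cis (Z) isomer.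

Step 14
Reactants: 23 (3S,3aS,4S,6Z,10Z,11aR)-10-{[(tert-butyldiphenylsilyl)oxy]methyl}-3,6-dimethyl-4-[(triethylsilyl)oxy]-3a,4,5,8,9,11a-hexahydrocyclodeca[b]furan-2(3H)-one
Product: 24 (3S,3aR,4S,6Z,10Z,11aR)-10-{[(tert-butyldiphenylsilyl)oxy]methyl}-4-hydroxy-3,6-dimethyl-3a,4,5,8,9,11a-hexahydrocyclodeca[b]furan-2(3H)-one
Conditions: HF·pyridine, pyridine, THF, 0 °C
Reagents that add atoms: none
Why: Buffered fluoride cleaves the triethylsilyl ether far faster than the tert-butyldiphenylsilyl ether (selective desilylation), freeing only the C8 hydroxyl.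

Step 15
Reactants: 25 [(tert-butyldimethylsilyl)oxy]acetaldehyde; 26 ethyl 2-(triphenyl-λ5-phosphanylidene)propanoate
Product: 27 ethyl (2E)-4-[(tert-butyldimethylsilyl)oxy]-2-methylbut-2-enoate
Conditions: CH2Cl2, rt
Reagents that add atoms: none
Why: Wittig olefination with the stabilised α-methyl ylide gives the (E)-trisubstituted enoate with high selectivity.

Step 16
Reactants: 27 ethyl (2E)-4-[(tert-butyldimethylsilyl)oxy]-2-methylbut-2-enoate
Product: 29 (2E)-4-[(tert-butyldimethylsilyl)oxy]-2-methylbut-2-enoic acid, via lithium carboxylate 28 (not isolated)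
Conditions: LiOH, THF/MeOH/H2O, rt; 1 M HCl to pH 4, 0 °C
Reagents that add atoms: lithium hydroxide, [Li+].[OH-]
Why: Saponification of the ethyl ester leaves the primary silyl ether and the alkene geometry intact.

Step 17
Reactants: 29 (2E)-4-[(tert-butyldimethylsilyl)oxy]-2-methylbut-2-enoic acid; 24 (3S,3aR,4S,6Z,10Z,11aR)-10-{[(tert-butyldiphenylsilyl)oxy]methyl}-4-hydroxy-3,6-dimethyl-3a,4,5,8,9,11a-hexahydrocyclodeca[b]furan-2(3H)-one
Product: 31 (3S,3aR,4S,6Z,10Z,11aR)-10-{[(tert-butyldiphenylsilyl)oxy]methyl}-3,6-dimethyl-2-oxo-2,3,3a,4,5,8,9,11a-octahydrocyclodeca[b]furan-4-yl (2E)-4-[(tert-butyldimethylsilyl)oxy]-2-methylbut-2-enoate, via mixed anhydride 30 (not isolated)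
Conditions: 29, 2,4,6-trichlorobenzoyl chloride, Et3N, THF, rt; then 24, DMAP, toluene, rt
Reagents that add atoms: none
Why: Yamaguchi esterification acylates the hindered secondary C8 hydroxyl through the mixed anhydride and DMAP acyl transfer, with retention at C8 and without disturbing the lactone.

Step 18
Reactants: 31 (3S,3aR,4S,6Z,10Z,11aR)-10-{[(tert-butyldiphenylsilyl)oxy]methyl}-3,6-dimethyl-2-oxo-2,3,3a,4,5,8,9,11a-octahydrocyclodeca[b]furan-4-yl (2E)-4-[(tert-butyldimethylsilyl)oxy]-2-methylbut-2-enoate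
Product: 32 (3S,3aR,4S,6Z,10Z,11aR)-10-(hydroxymethyl)-3,6-dimethyl-2-oxo-2,3,3a,4,5,8,9,11a-octahydrocyclodeca[b]furan-4-yl (2E)-4-hydroxy-2-methylbut-2-enoate
Conditions: HF·pyridine, pyridine, THF, 0 °C to rt
Reagents that add atoms: none
Why: Buffered fluoride-mediated global desilylation frees both primary allylic hydroxyls without base, so neither the esters, the lactone nor C11 are disturbed.

## Compound list

1 | prop-2-yn-1-ol | C#CCO | starting material
2 | tert-butyl(diphenyl)(prop-2-yn-1-yloxy)silane | C#CCO[Si](c1ccccc1)(c1ccccc1)C(C)(C)C | intermediate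
3 | lithium acetylide of 2 | [Li]C#CCO[Si](c1ccccc1)(c1ccccc1)C(C)(C)C | intermediate
4 | methyl 4-[(tert-butyldiphenylsilyl)oxy]but-2-ynoate | COC(=O)C#CCO[Si](c1ccccc1)(c1ccccc1)C(C)(C)C | intermediate
5 | methyl (2E)-3-{[(tert-butyldiphenylsilyl)oxy]methyl}-2-cupriohepta-2,6-dienoate (Cu cis to butenyl) | COC(=O)/C([Cu])=C(\CO[Si](c1ccccc1)(c1ccccc1)C(C)(C)C)CCC=C | intermediate
6 | methyl (2Z)-3-{[(tert-butyldiphenylsilyl)oxy]methyl}hepta-2,6-dienoate | COC(=O)/C=C(\CO[Si](c1ccccc1)(c1ccccc1)C(C)(C)C)CCC=C | intermediate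
7 | (2Z)-3-{[(tert-butyldiphenylsilyl)oxy]methyl}hepta-2,6-dien-1-ol | OC/C=C(\CO[Si](c1ccccc1)(c1ccccc1)C(C)(C)C)CCC=C | intermediate
8 | (2Z)-3-{[(tert-butyldiphenylsilyl)oxy]methyl}hepta-2,6-dienal | O=C/C=C(\CO[Si](c1ccccc1)(c1ccccc1)C(C)(C)C)CCC=C | intermediate
9 | (4S)-4-benzyl-1,3-oxazolidin-2-one | O=C1N[C@@H](Cc2ccccc2)CO1 | starting material
10 | methyl 4-chloro-4-oxobutanoate | COC(=O)CCC(=O)Cl | starting material
11 | N-lithio derivative of 9 | [Li]N1C(=O)OC[C@@H]1Cc1ccccc1 | intermediate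
12 | methyl 4-[(4S)-4-benzyl-2-oxo-1,3-oxazolidin-3-yl]-4-oxobutanoate | COC(=O)CCC(=O)N1C(=O)OC[C@@H]1Cc1ccccc1 | intermediate
13 | dibutylboron (Z)-enolate of 12 | CCCCB(CCCC)O/C(=C\CC(=O)OC)N1C(=O)OC[C@@H]1Cc1ccccc1 | intermediate
14 | methyl (3S,4R,5Z)-3-{[(4S)-4-benzyl-2-oxo-1,3-oxazolidin-3-yl]carbonyl}-6-{[(tert-butyldiphenylsilyl)oxy]methyl}-4-hydroxydeca-5,9-dienoate | C=CCC/C(CO[Si](c1ccccc1)(c1ccccc1)C(C)(C)C)=C/[C@@H](O)[C@H](CC(=O)OC)C(=O)N1C(=O)OC[C@@H]1Cc1ccccc1 | intermediate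
15 | (4S)-4-benzyl-3-{[(2R,3S)-2-[(1Z)-2-{[(tert-butyldiphenylsilyl)oxy]methyl}hexa-1,5-dien-1-yl]-5-oxooxolan-3-yl]carbonyl}-1,3-oxazolidin-2-one | C=CCC/C(CO[Si](c1ccccc1)(c1ccccc1)C(C)(C)C)=C/[C@H]1OC(=O)C[C@@H]1C(=O)N1C(=O)OC[C@@H]1Cc1ccccc1 | intermediate
16 | (4R,5R)-5-[(1Z)-2-{[(tert-butyldiphenylsilyl)oxy]methyl}hexa-1,5-dien-1-yl]-4-(hydroxymethyl)oxolan-2-one | C=CCC/C(CO[Si](c1ccccc1)(c1ccccc1)C(C)(C)C)=C/[C@H]1OC(=O)C[C@@H]1CO | intermediate
17 | (2R,3S)-2-[(1Z)-2-{[(tert-butyldiphenylsilyl)oxy]methyl}hexa-1,5-dien-1-yl]-5-oxooxolane-3-carbaldehyde | C=CCC/C(CO[Si](c1ccccc1)(c1ccccc1)C(C)(C)C)=C/[C@H]1OC(=O)C[C@@H]1C=O | intermediate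
18 | O-(diisopinocampheylboryl) borinate ester of 19 | C=CCC/C(CO[Si](c1ccccc1)(c1ccccc1)C(C)(C)C)=C/[C@H]1OC(=O)C[C@@H]1[C@@H](OB([C@@H]2C[C@@H]3C[C@H]([C@H]2C)C3(C)C)[C@@H]2C[C@@H]3C[C@H]([C@H]2C)C3(C)C)CC(C)=C | intermediate
19 | (4R,5R)-5-[(1Z)-2-{[(tert-butyldiphenylsilyl)oxy]methyl}hexa-1,5-dien-1-yl]-4-[(1S)-1-hydroxy-3-methylbut-3-en-1-yl]oxolan-2-one | C=CCC/C(CO[Si](c1ccccc1)(c1ccccc1)C(C)(C)C)=C/[C@H]1OC(=O)C[C@@H]1[C@@H](O)CC(C)=C | intermediate
20 | (4S,5R)-5-[(1Z)-2-{[(tert-butyldiphenylsilyl)oxy]methyl}hexa-1,5-dien-1-yl]-4-[(1S)-3-methyl-1-[(triethylsilyl)oxy]but-3-en-1-yl]oxolan-2-one | C=CCC/C(CO[Si](c1ccccc1)(c1ccccc1)C(C)(C)C)=C/[C@H]1OC(=O)C[C@@H]1[C@@H](O[Si](CC)(CC)CC)CC(C)=C | intermediate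
21 | lithium enolate of 20 | C=CCC/C(CO[Si](c1ccccc1)(c1ccccc1)C(C)(C)C)=C/[C@H]1OC(O[Li])=C[C@@H]1[C@@H](O[Si](CC)(CC)CC)CC(C)=C | intermediate
22 | (3S,4S,5R)-5-[(1Z)-2-{[(tert-butyldiphenylsilyl)oxy]methyl}hexa-1,5-dien-1-yl]-3-methyl-4-[(1S)-3-methyl-1-[(triethylsilyl)oxy]but-3-en-1-yl]oxolan-2-one | C=CCC/C(CO[Si](c1ccccc1)(c1ccccc1)C(C)(C)C)=C/[C@H]1OC(=O)[C@@H](C)[C@@H]1[C@@H](O[Si](CC)(CC)CC)CC(C)=C | intermediate
23 | (3S,3aS,4S,6Z,10Z,11aR)-10-{[(tert-butyldiphenylsilyl)oxy]methyl}-3,6-dimethyl-4-[(triethylsilyl)oxy]-3a,4,5,8,9,11a-hexahydrocyclodeca[b]furan-2(3H)-one | C/C1=C/CC/C(CO[Si](c2ccccc2)(c2ccccc2)C(C)(C)C)=C/[C@H]2OC(=O)[C@@H](C)[C@@H]2[C@@H](O[Si](CC)(CC)CC)C1 | intermediate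
24 | (3S,3aR,4S,6Z,10Z,11aR)-10-{[(tert-butyldiphenylsilyl)oxy]methyl}-4-hydroxy-3,6-dimethyl-3a,4,5,8,9,11a-hexahydrocyclodeca[b]furan-2(3H)-one | C/C1=C/CC/C(CO[Si](c2ccccc2)(c2ccccc2)C(C)(C)C)=C/[C@H]2OC(=O)[C@@H](C)[C@@H]2[C@@H](O)C1 | intermediate
25 | [(tert-butyldimethylsilyl)oxy]acetaldehyde | O=CCO[Si](C)(C)C(C)(C)C | starting material
26 | ethyl 2-(triphenyl-λ5-phosphanylidene)propanoate | CCOC(=O)C(C)=P(c1ccccc1)(c1ccccc1)c1ccccc1 | starting material
27 | ethyl (2E)-4-[(tert-butyldimethylsilyl)oxy]-2-methylbut-2-enoate | CCOC(=O)/C(C)=C/CO[Si](C)(C)C(C)(C)C | intermediate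
28 | lithium (2E)-4-[(tert-butyldimethylsilyl)oxy]-2-methylbut-2-enoate | [Li+].[O-]C(=O)/C(C)=C/CO[Si](C)(C)C(C)(C)C | intermediate
29 | (2E)-4-[(tert-butyldimethylsilyl)oxy]-2-methylbut-2-enoic acid | OC(=O)/C(C)=C/CO[Si](C)(C)C(C)(C)C | intermediate
30 | (2E)-4-[(tert-butyldimethylsilyl)oxy]-2-methylbut-2-enoic 2,4,6-trichlorobenzoic anhydride | O=C(OC(=O)/C(C)=C/CO[Si](C)(C)C(C)(C)C)c1c(Cl)cc(Cl)cc1Cl | intermediate
31 | (3S,3aR,4S,6Z,10Z,11aR)-10-{[(tert-butyldiphenylsilyl)oxy]methyl}-3,6-dimethyl-2-oxo-2,3,3a,4,5,8,9,11a-octahydrocyclodeca[b]furan-4-yl (2E)-4-[(tert-butyldimethylsilyl)oxy]-2-methylbut-2-enoate | C/C1=C/CC/C(CO[Si](c2ccccc2)(c2ccccc2)C(C)(C)C)=C/[C@H]2OC(=O)[C@@H](C)[C@@H]2[C@@H](OC(=O)/C(C)=C/CO[Si](C)(C)C(C)(C)C)C1 | intermediate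
32 | (3S,3aR,4S,6Z,10Z,11aR)-10-(hydroxymethyl)-3,6-dimethyl-2-oxo-2,3,3a,4,5,8,9,11a-octahydrocyclodeca[b]furan-4-yl (2E)-4-hydroxy-2-methylbut-2-enoate | C/C1=C/CC/C(CO)=C/[C@H]2OC(=O)[C@@H](C)[C@@H]2[C@@H](OC(=O)/C(C)=C/CO)C1 | target

## Step count and risks

Total steps: 18. Longest linear sequence: 15 (steps 1–5, 7–14, 17, 18); steps 6, 15 and 16 are side branches.

Most likely to fail:

Step 13 (ring-closing metathesis). Closing a ten-membered ring with a trisubstituted alkene competes with oligomerisation, and a ruthenium carbene that engages the hindered C4=C5 bond could cut the chain and form a cyclohexene. Fallback: close the ring only after the side chain is attached. Setting out from 22, HF·pyridine/pyridine in THF at 0 °C frees the C8 hydroxyl to give the diene alcohol F1. Yamaguchi esterification of F1 with acid 29 (through anhydride 30) gives the diene ester F2. Metathesis of F2 with RuCl2(=CHPh)(H2IMes)(PCy3) in dilute toluene then closes the ring on a substrate whose C8 substituent is the planar ester of the natural product instead of a bulky silyl ether; the trisubstituted, electron-poor side-chain alkene is not expected to take part. This comes back to the route at 31, and step 18 follows.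

Step 10 (methallylboration). The β-acyloxy aldehyde 17 is prone to elimination, and the reagent may be mismatched with the C7 stereocentre, which would lower the C8 selectivity. Fallback: build C8–C9 by an organocatalytic aldol and make the alkene afterwards. Setting out from 17, D-proline (30 mol %) in acetone/DMSO at rt gives the (8S)-β-hydroxy ketone F3; L-proline gives the (R)-ketol from α-branched aldehydes, so the D-catalyst is used. TESOTf/2,6-lutidine converts F3 into the silyl ether F4. Methylenation of the methyl ketone of F4 with Zn, CH2Br2 and TiCl4 in THF, which leaves lactones alone, comes back to the route at 20.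

Step 8 (reductive auxiliary removal). The lactone may be partly reduced, and the β-hydroxymethyl lactone 16 can translactonise under the basic borohydride conditions. Fallback: avoid the alcohol altogether. Setting out from 15, EtSLi (EtSH, n-BuLi, THF, 0 °C) exchanges the auxiliary for a thioester to give the S-ethyl thioester F5. Fukuyama reduction of F5 with Et3SiH over Pd/CaCO3 poisoned with Pb(OAc)2 in acetone, chosen to spare the alkenes, comes back to the route at aldehyde 17, skipping 16.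

Further compounds

F1 | step 13 | (3S,4R,5R)-5-[(1Z)-2-{[(tert-butyldiphenylsilyl)oxy]methyl}hexa-1,5-dien-1-yl]-4-[(1S)-1-hydroxy-3-methylbut-3-en-1-yl]-3-methyloxolan-2-one | C=CCC/C(CO[Si](c1ccccc1)(c1ccccc1)C(C)(C)C)=C/[C@H]1OC(=O)[C@@H](C)[C@@H]1[C@@H](O)CC(C)=C
F2 | step 13 | (1S)-1-[(2R,3R,4S)-2-[(1Z)-2-{[(tert-butyldiphenylsilyl)oxy]methyl}hexa-1,5-dien-1-yl]-4-methyl-5-oxooxolan-3-yl]-3-methylbut-3-en-1-yl (2E)-4-[(tert-butyldimethylsilyl)oxy]-2-methylbut-2-enoate | C=CCC/C(CO[Si](c1ccccc1)(c1ccccc1)C(C)(C)C)=C/[C@H]1OC(=O)[C@@H](C)[C@@H]1[C@@H](OC(=O)/C(C)=C/CO[Si](C)(C)C(C)(C)C)CC(C)=C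
F3 | step 10 | (4R,5R)-5-[(1Z)-2-{[(tert-butyldiphenylsilyl)oxy]methyl}hexa-1,5-dien-1-yl]-4-[(1S)-1-hydroxy-3-oxobutyl]oxolan-2-one | C=CCC/C(CO[Si](c1ccccc1)(c1ccccc1)C(C)(C)C)=C/[C@H]1OC(=O)C[C@@H]1[C@@H](O)CC(C)=O
F4 | step 10 | (4S,5R)-5-[(1Z)-2-{[(tert-butyldiphenylsilyl)oxy]methyl}hexa-1,5-dien-1-yl]-4-[(1S)-3-oxo-1-[(triethylsilyl)oxy]butyl]oxolan-2-one | C=CCC/C(CO[Si](c1ccccc1)(c1ccccc1)C(C)(C)C)=C/[C@H]1OC(=O)C[C@@H]1[C@@H](O[Si](CC)(CC)CC)CC(C)=O
F5 | step 8 | S-ethyl (2R,3S)-2-[(1Z)-2-{[(tert-butyldiphenylsilyl)oxy]methyl}hexa-1,5-dien-1-yl]-5-oxooxolane-3-carbothioate | C=CCC/C(CO[Si](c1ccccc1)(c1ccccc1)C(C)(C)C)=C/[C@H]1OC(=O)C[C@@H]1C(=O)SCC
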